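**Plan**

- Retrosynthesis (gibberellin numbering): the acids come from methyl esters and a C20 aldehyde; C4–C18 is cut (enolate methylation); ring A is cut at C1–C2 and C5–C10 ([4+2]); the diene C2=C3–C4(CO2Me)=C5 is stored as a cyclobutene (extra C2–C5 bond) and joined to C6 by a C5–C6 cut; then C13–C16 (ring D), C8–C15 and C8–C6 (quaternary C8), C9–C11 and C8–C14 (ring C).
- Enabling feature: ring A is a cyclohexane whose C10 and C4 each carry a carboxyl carbon (C20, C19) and which shares the C5–C10 bond with the five-membered ring B. A C20-activated C10=C1 dienophile and an ester-bearing C2–C5 diene, held by the three-atom tether C6–C8–C9 of the bicyclo[3.2.1]octane (rings C and D), therefore close rings A and B together.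
- Forward order: ring C (organocatalytic Michael/aldol), quaternary C8 (two conjugate additions), ring D (ketyl–alkyne cyclisation), cyclobutene on C6, dienophile on C9, rings A and B in one thermal operation, then C18 and the free acids.
- Stereochemistry: C9 from the organocatalyst; C8 anti to the C9 chain; C13 by the bridge; C5 and C10 in the key step from C8/C9 through an endo transition state; C6 by equilibration in the key step; C4 by methylation anti to the axial C10 ester.

Key step: step 11

Assumption: 1 and 11 are treated as catalogue compounds, and compounds 16 to 21 are handled as mixtures of epimers at C6 (and at the cyclobutene carbon C5), because step 11 erases C5 and equilibrates C6.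

**Route**

Step 1
Reactants: 1 4-[(tert-butyldiphenylsilyl)oxy]butanal; 2 but-3-en-2-one
Product: 4 (4S)-4-{2-[(tert-butyldiphenylsilyl)oxy]ethyl}cyclohex-2-en-1-one, via Michael adduct 3 (not isolated)
Conditions: (S)-2-[methoxy(diphenyl)methyl]pyrrolidine (5 mol%), ethyl 3,4-dihydroxybenzoate (20 mol%), neat, 4 °C; then LiOH (0.1 equiv), i-PrOH, rt
Reagents that add atoms: none
Why: Enamine-catalysed Michael addition of the aldehyde to the enone (the diarylprolinol ether shields one enamine face and so sets C9; the (S)-catalyst is the one expected from the usual model) followed by intramolecular aldol condensation, which closes ring C as in the organocatalytic Robinson-type annulation to 4-substituted cyclohexenones.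

Step 2
Reactants: 4 (4S)-4-{2-[(tert-butyldiphenylsilyl)oxy]ethyl}cyclohex-2-en-1-one; 5 tert-butyl[(1-methoxyethenyl)oxy]dimethylsilane
Product: 6 methyl 2-[(1S,6S)-3-[(tert-butyldimethylsilyl)oxy]-6-{2-[(tert-butyldiphenylsilyl)oxy]ethyl}cyclohex-2-en-1-yl]acetate
Conditions: TBSOTf (5 mol%), CH2Cl2, −78 °C
Reagents that add atoms: none
Why: Mukaiyama–Michael addition with silyl transfer should put the C6–C7 acetate arm on C8 (anti to the C9 chain, a centre that step 3 removes again) and deliver the regiodefined silyl enol ether needed next.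

Step 3
Reactants: 6 methyl 2-[(1S,6S)-3-[(tert-butyldimethylsilyl)oxy]-6-{2-[(tert-butyldiphenylsilyl)oxy]ethyl}cyclohex-2-en-1-yl]acetate
Product: 7 methyl 2-[(6S)-6-{2-[(tert-butyldiphenylsilyl)oxy]ethyl}-3-oxocyclohex-1-en-1-yl]acetate
Conditions: Pd(OAc)2 (10 mol%), O2 (1 atm), DMSO, 40 °C
Reagents that add atoms: none
Why: Saegusa–Ito oxidation (palladium enolate, β-hydride elimination of the C8 hydrogen, O2 reoxidises zerovalent palladium) should regenerate the enone, which now carries the acetate arm on C8.

Step 4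
Reactants: 7 methyl 2-[(6S)-6-{2-[(tert-butyldiphenylsilyl)oxy]ethyl}-3-oxocyclohex-1-en-1-yl]acetate; 8 tributyl(propa-1,2-dien-1-yl)stannane
Product: 9 methyl 2-[(1R,2S)-2-{2-[(tert-butyldiphenylsilyl)oxy]ethyl}-5-oxo-1-(prop-2-yn-1-yl)cyclohexyl]acetate
Conditions: TiCl4 (2 equiv), CH2Cl2, −78 °C; H2O
Reagents that add atoms: none
Why: Lewis acid mediated conjugate propargylation (SE2′ attack of the allenylstannane, the propargyl counterpart of the Hosomi–Sakurai reaction) should occur axially and anti to the pseudoaxial C9 chain, which sets the quaternary C8 with the C6 arm cis and the propargyl group trans to that chain.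

Step 5
Reactants: 9 methyl 2-[(1R,2S)-2-{2-[(tert-butyldiphenylsilyl)oxy]ethyl}-5-oxo-1-(prop-2-yn-1-yl)cyclohexyl]acetate
Product: 10 methyl 2-[2-{2-[(tert-butyldiphenylsilyl)oxy]ethyl}-5-hydroxy-6-methylidenebicyclo[3.2.1]octan-1-yl]acetate (rings C and D; C8 C9 C13 configured as in the target)
Conditions: SmI2 (2.5 equiv), HMPA, t-BuOH, THF, 0 °C
Reagents that add atoms: none
Why: Ketyl–alkyne reductive cyclisation (5-exo-dig attack of the C13 ketyl on C16) should close ring D and give at once the bridgehead C13 alcohol and the C16=C17 exocyclic methylene; the C13 configuration is dictated by the bridge.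

Step 6
Reactants: 11 tert-butyl(ethenyloxy)dimethylsilane; 12 methyl prop-2-ynoate
Product: 13 methyl 4-[(tert-butyldimethylsilyl)oxy]cyclobut-1-ene-1-carboxylate (racemic)
Conditions: EtAlCl2 (20 mol%), CH2Cl2, −78 °C
Reagents that add atoms: none
Why: Lewis acid catalysed stepwise [2+2] cycloaddition of a silyl enol ether to a propiolate: the nucleophilic CH2 of 11 attacks the β-carbon of 12 and the allenolate closes on the oxocarbenium carbon, which gives the 4-silyloxy regioisomer; the racemate serves because this carbon becomes sp2 in step 7.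

Step 7
Reactants: 10 methyl 2-[2-{2-[(tert-butyldiphenylsilyl)oxy]ethyl}-5-hydroxy-6-methylidenebicyclo[3.2.1]octan-1-yl]acetate; 13 methyl 4-[(tert-butyldimethylsilyl)oxy]cyclobut-1-ene-1-carboxylate
Product: 16 cyclobutene diester (C6 joined to the cyclobutene carbon C5; both epimers at C6 and C5), via dilithio derivative 14 (not isolated), via cyclobutane ester enolate 15 (not isolated)
Conditions: LiN(i-Pr)2 (2.2 equiv), THF, −78 °C; 13 (1.5 equiv), −78 to 0 °C; AcOH
Reagents that add atoms: none
Why: Conjugate addition of the ester enolate to the strained cyclobutene ester followed by E1cB loss of silanolate (overall SN2′) should join C6 to C5 and move the ring double bond to C3=C4; C6 and C5 form without useful control, which is accepted because step 11 destroys C5 and equilibrates C6.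

Step 8
Reactants: 16 cyclobutene diester
Product: 17 primary alcohol (C20 hydroxyl free)
Conditions: HF·pyridine, THF, 0 °C to rt
Reagents that add atoms: none
Why: Fluoride cleavage of the primary silyl ether; the bridgehead tertiary alcohol cannot ionise and the cyclobutene ester is inert.

Step 9
Reactants: 17 primary alcohol
Product: 18 aldehyde (C20 formyl)
Conditions: Dess–Martin periodinane, CH2Cl2, rt
Reagents that add atoms: none
Why: Dess–Martin oxidation of the primary alcohol; the tertiary C13 alcohol cannot be oxidised.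

Step 10
Reactants: 18 aldehyde
Product: 20 2-substituted acrolein (C10=C1 with C20 formyl), via Mannich base 19 (not isolated)
Conditions: CH2=NMe2+ I− (2 equiv), Et3N (1.5 equiv), CH2Cl2, rt
Reagents that add atoms: N,N-dimethylmethyleneiminium iodide, C=[N+](C)C.[I-]
Why: Mannich reaction of the aldehyde and β-elimination of dimethylamine (α-methylenation) should give the dienophile C10=C1 activated by C20; the cyclobutene keeps the diene masked.

Step 11
Reactants: 20 2-substituted acrolein
Product: 22 dimethyl 13-hydroxy-20-oxo-18-nor-ent-gibberella-3,16-diene-7,19-dioate, via triene 21 (not isolated)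
Conditions: Et3N (0.5 equiv), BHT (cat.), MeCN (0.01 M), 140 °C, sealed tube
Reagents that add atoms: none
Why: On heating, the cyclobutene opens by conrotatory 4π electrocyclic ring opening (the C2–C5 bond breaks, release of ring strain drives it, and the C6 substituent rotates outward) to the (E)-diene C2=C3–C4(CO2Me)=C5, which is trapped by the tethered acrolein C10=C1 in an intramolecular Diels–Alder reaction that forms C1–C2 and C5–C10. The closest known reactions are cyclobutene (or benzocyclobutene) ring opening with in situ Diels–Alder trapping and the type 1 intramolecular Diels–Alder reaction of 1,6,8-nonatrienes. Ring A is closed as the six-membered ring of the [4+2] cycloaddition (both new bonds), and ring B as the five-membered ring of the hydrindane by the C5–C10 bond between the diene terminus and the substituted dienophile carbon across the C6–C8–C9 tether. C10 and C5 are controlled by C8 and C9 of the rigid bicyclo[3.2.1]octane, which allow one sense of approach, and by the transition state with the formyl group endo and the tether exo, which gives the trans A/B junction (H5 anti to C20). C6 is controlled by the substrate: in triene 21 H6 is α to the C7 ester and γ to the C19 enoate, so Et3N should equilibrate it, and only the epimer that places H6 (not C7) next to the C19 ester (allylic 1,3-strain) should cyclise, which puts C7 trans to C4. The step needs the E diene geometry (secured by torquoselectivity), the regiochemistry (secured by the tether) and chemoselectivity over C16=C17 (unactivated, and able to give only a bridged ring).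

Step 12
Reactants: 22 dimethyl 13-hydroxy-20-oxo-18-nor-ent-gibberella-3,16-diene-7,19-dioate
Product: 24 trimethyl 13-hydroxy-18-nor-ent-gibberella-3,16-diene-7,19,20-trioate, via carboxylic acid 23 (not isolated)
Conditions: NaClO2, NaH2PO4, 2-methylbut-2-ene, t-BuOH/H2O, rt; then TMSCHN2, MeOH/PhMe, 0 °C
Reagents that add atoms: sodium chlorite, [Na+].[O-]Cl=O; trimethylsilyldiazomethane, C[Si](C)(C)C=[N+]=[N-]
Why: Pinnick oxidation of the neopentyl C20 aldehyde (2-methylbut-2-ene keeps HOCl from the two alkenes) and esterification of the crude acid with the diazoalkane; no stereocentre is touched.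

Step 13
Reactants: 24 trimethyl 13-hydroxy-18-nor-ent-gibberella-3,16-diene-7,19,20-trioate
Product: 26 trimethyl 13-hydroxy-ent-gibberell-16-ene-7,19,20-trioate, via lithium enolate 25 (not isolated)
Conditions: LiBH(s-Bu)3 (1.3 equiv), THF, −78 °C; MeI (5 equiv), −78 to 0 °C
Reagents that add atoms: iodomethane, CI
Why: Conjugate hydride reduction of the C3=C4 enoate should give the C4 ester enolate regiospecifically, and methylation from the β-face, anti to the axial C10 ester (reductive alkylation with equatorial attack, as in the podocarpate series), sets C4 with C19 α and C18 β.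

Step 14
Reactants: 26 trimethyl 13-hydroxy-ent-gibberell-16-ene-7,19,20-trioate
Product: 27 13-hydroxy-ent-gibberell-16-ene-7,19,20-trioic acid (the target gibberellin triacid)
Conditions: n-PrSLi (excess), HMPA, rt; then aq. HCl
Reagents that add atoms: none
Why: SN2 demethylation of the three hindered methyl esters by thiolate, the usual release of gibberellin acids, should leave the alkene, the tertiary alcohol and every stereocentre untouched.

**Compound list**

1 | 4-[(tert-butyldiphenylsilyl)oxy]butanal | O=CCCCO[Si](c1ccccc1)(c1ccccc1)C(C)(C)C | starting material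
2 | but-3-en-2-one (methyl vinyl ketone) | CC(=O)C=C | starting material
3 | (2S)-2-{2-[(tert-butyldiphenylsilyl)oxy]ethyl}-5-oxohexanal | O=C[C@H](CCO[Si](c1ccccc1)(c1ccccc1)C(C)(C)C)CCC(C)=O | intermediate
4 | (4S)-4-{2-[(tert-butyldiphenylsilyl)oxy]ethyl}cyclohex-2-en-1-one | O=C1C=C[C@H](CCO[Si](c2ccccc2)(c2ccccc2)C(C)(C)C)CC1 | intermediate
5 | tert-butyl[(1-methoxyethenyl)oxy]dimethylsilane | C=C(OC)O[Si](C)(C)C(C)(C)C | starting material
6 | methyl 2-[(1S,6S)-3-[(tert-butyldimethylsilyl)oxy]-6-{2-[(tert-butyldiphenylsilyl)oxy]ethyl}cyclohex-2-en-1-yl]acetate (1,6-trans) | COC(=O)C[C@@H]1C=C(O[Si](C)(C)C(C)(C)C)CC[C@H]1CCO[Si](c1ccccc1)(c1ccccc1)C(C)(C)C | intermediate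
7 | methyl 2-[(6S)-6-{2-[(tert-butyldiphenylsilyl)oxy]ethyl}-3-oxocyclohex-1-en-1-yl]acetate | COC(=O)CC1=CC(=O)CC[C@H]1CCO[Si](c1ccccc1)(c1ccccc1)C(C)(C)C | intermediate
8 | tributyl(propa-1,2-dien-1-yl)stannane | C=C=C[Sn](CCCC)(CCCC)CCCC | starting material
9 | methyl 2-[(1R,2S)-2-{2-[(tert-butyldiphenylsilyl)oxy]ethyl}-5-oxo-1-(prop-2-yn-1-yl)cyclohexyl]acetate (propargyl trans to the silyloxyethyl chain) | COC(=O)C[C@@]1(CC#C)CC(=O)CC[C@H]1CCO[Si](c1ccccc1)(c1ccccc1)C(C)(C)C | intermediate
10 | methyl 2-[2-{2-[(tert-butyldiphenylsilyl)oxy]ethyl}-5-hydroxy-6-methylidenebicyclo[3.2.1]octan-1-yl]acetate (C8, C9, C13 as in the target) | C=C1C[C@]2(CC(=O)OC)C[C@@]1(O)CC[C@H]2CCO[Si](c1ccccc1)(c1ccccc1)C(C)(C)C | intermediate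
11 | tert-butyl(ethenyloxy)dimethylsilane | C=CO[Si](C)(C)C(C)(C)C | starting material
12 | methyl prop-2-ynoate | C#CC(=O)OC | starting material
13 | methyl 4-[(tert-butyldimethylsilyl)oxy]cyclobut-1-ene-1-carboxylate (racemic) | COC(=O)C1=CCC1O[Si](C)(C)C(C)(C)C | intermediate
14 | dilithio derivative of 10 (C13 lithium alkoxide, C6 lithium ester enolate) | C=C1C[C@]2(C=C(OC)O[Li])C[C@@]1(O[Li])CC[C@H]2CCO[Si](c1ccccc1)(c1ccccc1)C(C)(C)C | intermediate
15 | lithium enolate of the Michael adduct (2-substituted 4-silyloxycyclobutane-1-carboxylate; C13 lithium alkoxide) | C=C1C[C@]2(C(C(=O)OC)C3CC(O[Si](C)(C)C(C)(C)C)C3=C(OC)O[Li])C[C@@]1(O[Li])CC[C@H]2CCO[Si](c1ccccc1)(c1ccccc1)C(C)(C)C | intermediate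
16 | methyl 4-{1-[2-{2-[(tert-butyldiphenylsilyl)oxy]ethyl}-5-hydroxy-6-methylidenebicyclo[3.2.1]octan-1-yl]-2-methoxy-2-oxoethyl}cyclobut-1-ene-1-carboxylate (both epimers at C6 and at cyclobutene C5) | C=C1C[C@]2(C(C(=O)OC)C3CC=C3C(=O)OC)C[C@@]1(O)CC[C@H]2CCO[Si](c1ccccc1)(c1ccccc1)C(C)(C)C | intermediate
17 | methyl 4-{1-[5-hydroxy-2-(2-hydroxyethyl)-6-methylidenebicyclo[3.2.1]octan-1-yl]-2-methoxy-2-oxoethyl}cyclobut-1-ene-1-carboxylate (epimers as in 16) | C=C1C[C@]2(C(C(=O)OC)C3CC=C3C(=O)OC)C[C@@]1(O)CC[C@H]2CCO | intermediate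
18 | methyl 4-{1-[5-hydroxy-6-methylidene-2-(2-oxoethyl)bicyclo[3.2.1]octan-1-yl]-2-methoxy-2-oxoethyl}cyclobut-1-ene-1-carboxylate (epimers as in 16) | C=C1C[C@]2(C(C(=O)OC)C3CC=C3C(=O)OC)C[C@@]1(O)CC[C@H]2CC=O | intermediate
19 | Mannich base: the 2-[1-(dimethylamino)-3-oxopropan-2-yl] analogue of 18 | C=C1C[C@]2(C(C(=O)OC)C3CC=C3C(=O)OC)C[C@@]1(O)CC[C@H]2C(CN(C)C)C=O | intermediate
20 | methyl 4-{1-[5-hydroxy-6-methylidene-2-(3-oxoprop-1-en-2-yl)bicyclo[3.2.1]octan-1-yl]-2-methoxy-2-oxoethyl}cyclobut-1-ene-1-carboxylate (epimers as in 16) | C=C1C[C@]2(C(C(=O)OC)C3CC=C3C(=O)OC)C[C@@]1(O)CC[C@H]2C(=C)C=O | intermediate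
21 | methyl (2Z)-2-{2-[5-hydroxy-6-methylidene-2-(3-oxoprop-1-en-2-yl)bicyclo[3.2.1]octan-1-yl]-3-methoxy-3-oxopropylidene}but-3-enoate (C6 epimers, interconverting) | C=C1C[C@]2(C(C(=O)OC)/C=C(\C(=O)OC)C=C)C[C@@]1(O)CC[C@H]2C(=C)C=O | intermediate
22 | dimethyl 13-hydroxy-20-oxo-18-nor-ent-gibberella-3,16-diene-7,19-dioate (natural configuration at C5, C6, C8, C9, C10, C13) | C=C1C[C@]23C[C@@]1(O)CC[C@H]2[C@]1(C=O)CCC=C(C(=O)OC)[C@H]1[C@@H]3C(=O)OC | intermediate
23 | 13-hydroxy-7,19-bis(methoxycarbonyl)-18-nor-ent-gibberella-3,16-dien-20-oic acid | C=C1C[C@]23C[C@@]1(O)CC[C@H]2[C@]1(C(=O)O)CCC=C(C(=O)OC)[C@H]1[C@@H]3C(=O)OC | intermediate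
24 | trimethyl 13-hydroxy-18-nor-ent-gibberella-3,16-diene-7,19,20-trioate | C=C1C[C@]23C[C@@]1(O)CC[C@H]2[C@]1(C(=O)OC)CCC=C(C(=O)OC)[C@H]1[C@@H]3C(=O)OC | intermediate
25 | lithium enolate of the C19 ester (C4=C19) formed by 1,4-reduction of 24 | C=C1C[C@]23C[C@@]1(O)CC[C@H]2[C@]1(C(=O)OC)CCCC(=C(OC)O[Li])[C@H]1[C@@H]3C(=O)OC | intermediate
26 | trimethyl 13-hydroxy-ent-gibberell-16-ene-7,19,20-trioate (trimethyl ester of the target) | C=C1C[C@]23C[C@@]1(O)CC[C@H]2[C@]1(C(=O)OC)CCC[C@@](C)(C(=O)OC)[C@H]1[C@@H]3C(=O)OC | intermediate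
27 | 13-hydroxy-ent-gibberell-16-ene-7,19,20-trioic acid (the target gibberellin triacid) | C=C1C[C@]23C[C@@]1(O)CC[C@H]2[C@]1(C(=O)O)CCC[C@@](C)(C(=O)O)[C@H]1[C@@H]3C(=O)O | target

**Step count and risks**

Total step count: 14. Longest linear sequence: 13 (steps 1 to 5 and 7 to 14; step 6 makes the side reagent 13).

Steps most likely to fail:

1. Step 11. What may go wrong: equilibration at C6 of the ring-opened triene lags behind the cycloaddition, or the amine moves the double bonds of 21 into full conjugation, so that the mismatched C6 epimer accumulates or cyclises through a strained transition state. Fallback (stereoconvergence after the cycloaddition instead of before it): from 20 the cascade is run without amine (PhMe, 150 °C). The natural C6 epimer should give 22 and the other the 6-epimeric adduct F1. The mixture is taken through steps 12 and 13, which should give the 6-epimeric acid F2, the 6-epimeric triester F3, its lithium enolate F4 and the 6-epimeric trimethyl ester F5. F5 is then equilibrated with NaOMe in MeOH (reflux) to 26, since C6 is the only enolisable centre and the C7 ester trans to C4 is the stable arrangement.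

2. Step 7. What may go wrong: premature ring opening of 13 to the silyloxy diene, Claisen-type acylation of the enolate, or failure of the E1cB step. Fallback (unsaturation introduced by syn-elimination instead of a preinstalled leaving group): from 10, dilithio derivative 14 is added to methyl cyclobut-1-ene-1-carboxylate (catalogue compound) and the new enolate is trapped with PhSeCl to give the selenide F6. Oxidation with H2O2/pyridine gives the selenoxide F7, whose syn-elimination toward the ring CH2 should return 16.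

3. Step 4. What may go wrong: 1,2-addition, no reaction at the fully substituted β-carbon, or protodestannylation of 8. Fallback (allylation, then construction of the alkyne): from 7, Hosomi–Sakurai allylation (allyltrimethylsilane, TiCl4, CH2Cl2, −78 °C) should give the allyl ketone F8. Ozonolysis (O3, CH2Cl2, −78 °C; Me2S) should give the keto aldehyde F9. Ohira–Bestmann homologation (dimethyl (1-diazo-2-oxopropyl)phosphonate, K2CO3, MeOH) should return 9.

**Further compounds**

F1 | step 11 | 6-epimer of adduct 22 | C=C1C[C@]23C[C@@]1(O)CC[C@H]2[C@]1(C=O)CCC=C(C(=O)OC)[C@H]1[C@H]3C(=O)OC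
F2 | step 11 | 6-epimer of acid 23 | C=C1C[C@]23C[C@@]1(O)CC[C@H]2[C@]1(C(=O)O)CCC=C(C(=O)OC)[C@H]1[C@H]3C(=O)OC
F3 | step 11 | 6-epimer of triester 24 | C=C1C[C@]23C[C@@]1(O)CC[C@H]2[C@]1(C(=O)OC)CCC=C(C(=O)OC)[C@H]1[C@H]3C(=O)OC
F4 | step 11 | 6-epimer of lithium enolate 25 | C=C1C[C@]23C[C@@]1(O)CC[C@H]2[C@]1(C(=O)OC)CCCC(=C(OC)O[Li])[C@H]1[C@H]3C(=O)OC
F5 | step 11 | 6-epimer of trimethyl ester 26 | C=C1C[C@]23C[C@@]1(O)CC[C@H]2[C@]1(C(=O)OC)CCC[C@@](C)(C(=O)OC)[C@H]1[C@H]3C(=O)OC
F6 | step 7 | selenide: methyl 1-(phenylselanyl)cyclobutane-1-carboxylate carrying the C6 side chain of 16 on its C2 | C=C1C[C@]2(C(C(=O)OC)C3CCC3([Se]c3ccccc3)C(=O)OC)C[C@@]1(O)CC[C@H]2CCO[Si](c1ccccc1)(c1ccccc1)C(C)(C)C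
F7 | step 7 | selenoxide of F6 | C=C1C[C@]2(C(C(=O)OC)C3CCC3([Se](=O)c3ccccc3)C(=O)OC)C[C@@]1(O)CC[C@H]2CCO[Si](c1ccccc1)(c1ccccc1)C(C)(C)C
F8 | step 4 | methyl 2-[(1R,2S)-2-{2-[(tert-butyldiphenylsilyl)oxy]ethyl}-5-oxo-1-(prop-2-en-1-yl)cyclohexyl]acetate | COC(=O)C[C@@]1(CC=C)CC(=O)CC[C@H]1CCO[Si](c1ccccc1)(c1ccccc1)C(C)(C)C
F9 | step 4 | methyl 2-[2-{2-[(tert-butyldiphenylsilyl)oxy]ethyl}-5-oxo-1-(2-oxoethyl)cyclohexyl]acetate (configured as F8) | COC(=O)C[C@@]1(CC=O)CC(=O)CC[C@H]1CCO[Si](c1ccccc1)(c1ccccc1)C(C)(C)C
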